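If the partner is fed over 1.0 min instead of charged at once, as in winter, the substrate may get a turn at the reagent, so I ask how fast the substrate takes reagent against how fast the partner arrives.

| flask | substrate | partner | reagent | temperature | remark | time |
|---|---|---|---|---|---|---|
| green | 0.20 M | 0.22 M | 0.21 M | 65 °C | run made earlier |  |
| ochre | 0.10 M | 0.22 M | 0.21 M | 80 °C | run made earlier |  |
| red | 0.15 M | 0.22 M | 0.21 M | 65 °C | run made earlier |  |
| grey | 0.20 M | 0.22 M | 0.42 M | 80 °C | run made earlier |  |
| autumn | 0.20 M | 0.220 M | 0.210 M |  | everything together at the start at 60 °C, warmed to 80 °C at 1.0 min | 2.5 min |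
| noon | 0.20 M (in portions, 3, over 1.0 min) | 0.220 M | 0.210 M | 80 °C | first portion at the start, last at 1.0 min | 2.5 min |
| summer | 0.20 M | 0.220 M (fed, over 1.0 min) | 0.210 M |  | the addition at 60 °C, then warmed to 80 °C; the feed brings no volume worth counting | 2.5 min |
| winter | 0.20 M | 0.220 M (fed, over 1.0 min) | 0.210 M | 80 °C | all else is in the flask from the start; the feed brings no volume worth counting | 2.5 min |
| midnight | 0.20 M | 0.220 M | 0.210 M | 80 °C | everything together at the start | 2.5 min |

green run (percent of the substrate charged)

| time / min | target / % | substrate / % |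
|---|---|---|
| 0.500 | 0.2 | 91.2 |
| 1.00 | 0.3 | 93.2 |
| 2.00 | 0.3 | 93.1 |
| 3.00 | 0 | 93.0 |

ochre run (percent of the substrate charged)

| time / s | target / % | substrate / % |
|---|---|---|
| 15.0 | 0 | 92.2 |
| 30.0 | 1.9 | 89.5 |
| 50.0 | 3.7 | 89.5 |
| 60.0 | 3.0 | 91.0 |
| 80.0 | 1.6 | 90.5 |
| 90.0 | 2.2 | 90.2 |

red run (percent of the substrate charged)

| time / min | target / % | substrate / % |
|---|---|---|
| 0.333 | 0 | 92.6 |
| 0.667 | 2.2 | 91.4 |
| 1.00 | 1.0 | 93.5 |
| 2.00 | 0.8 | 92.3 |
| 3.00 | 2.0 | 92.1 |

grey run (percent of the substrate charged)

| time / s | target / % | substrate / % |
|---|---|---|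
| 10.0 | 1.9 | 78.2 |
| 15.0 | 2.8 | 74.4 |
| 25.0 | 6.6 | 65.7 |
| 50.0 | 8.8 | 55.1 |
| 90.0 | 14.6 | 43.1 |

(readings scatter by 1 percentage point)

- the numbers in the tables scatter by 1 percentage point (one standard deviation)

- the flask that comes out highest in amount of target, in percent of the substrate charged, or "all alike" when all lie within 1.5 percentage points (autumn / noon / summer / winter / midnight / all alike)
- target at the end, in percent of the substrate charged, autumn
- target at the end, in percent of the substrate charged, noon
- target at the end, in percent of the substrate charged, summer
- target at the end, in percent of the substrate charged, winter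
- target at the end, in percent of the substrate charged, midnight

In green the substrate stalls at 93.0%, which I read as a share of 6.67% of the reagent charge going to substrate. I take the rest as lost to the partner. Grey charges reagent beyond its partner, and 78.2% of its substrate stands at 10.0 s. I take the reagent above the partner as what meets the substrate there. Scaled to the substrate of winter, that reading gives a pseudo-first-order constant for reagent loss to substrate of 1.48 min⁻¹, and it carries the scatter of the table.

Now I define the feed number: the fraction of the reagent charge that substrate takes per minute at the start, divided by the fraction that arriving partner takes. For winter it is 1.41, so substrate holds control at the start. Suppose partner is eaten on arrival and substrate stays near its charge. Then the reagent lasts 0.596 min, within the feed. The share of reagent reaching substrate is one minus the logarithm of one plus N, over N, which is 37.6%. So I expect winter to keep 60.5% of its substrate.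

Turned round, for winter to take no more of its substrate than a flask charged at once, this share must fall to the green share, which I use although green ran at 65 °C. At small N the share tends to N over two, so N must come down to 0.133. The feed number of winter stands ten times that value.

The forecast names winter, with autumn 2.3%, noon 1.8%, summer 3%, winter 11% and midnight 4.2%. For winter it says “partner starvation lets about 27% activate”. My reckoning has 39.5% of the substrate taken there, so we differ on that amount.

    2 open intermediate → homo product (k = 0.0793 L mol⁻¹ s⁻¹, Ea = 50.0 kJ mol⁻¹)
    open intermediate + second intermediate → target (k = 0.0734 L mol⁻¹ s⁻¹, Ea = 70.0 kJ mol⁻¹)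
    target ⇌ isomer of the product (K = 0.810, k = 0.112 s⁻¹, Ea = 85.0 kJ mol⁻¹, ΔH = −25.0 kJ mol⁻¹)
    reagent + partner → second intermediate (k = 2.38 L mol⁻¹ s⁻¹, Ea = 62.0 kJ mol⁻¹)
    reagent ⇌ dormant form (K = 3.05, k = 0.00914 s⁻¹, Ea = 103 kJ mol⁻¹, ΔH = −28.0 kJ mol⁻¹)
    substrate + reagent → open intermediate (k = 0.110 L mol⁻¹ s⁻¹, Ea = 70.0 kJ mol⁻¹)
    (constants at 80 °C)

The highest flask is winter, at 7.76%, with summer 5.58%, midnight 3.69%, autumn 2.99% and noon 1.64%. Winter ends with 66.9% of its substrate and midnight with 91.5%, against the 60.5% I reckoned for winter. The neighbour of winter charged with 0.80 M of substrate has a feed number of 5.63, a share of 66.4%, and a reckoned 82.6% of its substrate kept. That neighbour ends with 82.1% of its substrate and 1.58% of target.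

(The data come from a simulation on assumed constants; scatter was added.)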